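**Plan**
- On ring B the ketone sits on C6, with O1 (on C8a) para and the C7 hydroxyl ortho to it. Both aryl–oxygen bonds are therefore cut back to carbonyl-activated C–F bonds, O1–C8a first and C7–OH second.
- Further cuts are C4a–C4 (Sonogashira) and C6–C(=O) (aryllithium plus Weinreb amide). The carbonyl next to ring A is carried as a dimethyl ketal.
- Forward, symmetric 3,5-difluoroanisole is silyl-blocked at future C8, brominated at future C4a and acylated at future C6. The acylation brings in ring A and the two-carbon bridge at once.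
- Desilylation, alkynylation and cis semi-hydrogenation set up a tertiary alkoxide that displaces the C8a fluoride and closes ring C, the only ring built.
- The C7 fluoride is then exchanged for OH and the ketal is hydrolysed to the 1,2-dione.
- The target has no stereocentre. Its only geometric element, the cis C3=C4 bond, comes from the Lindlar reduction and is locked inside ring C.

Key step: step 9

Numbering: chromene numbering (O1, C2, C3, C4, C4a, C5–C8, C8a) is used for rings B and C, also in open-chain precursors. Ring A is the 4-methoxyphenyl ring.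
Assumption: the o-hydroxybenzil is taken in the open 1,2-dione form drawn for the target, although it may equilibrate in solution with its cyclic hemiketal.
Handling remark: compounds 10 to 18 contain an α,α-dimethoxy aryl ketone, a chromophore prone to photochemical α-cleavage, so they would be kept away from daylight and UV.

Step 1
Reactants: 1 3,5-difluoroanisole
Product: 3 (2,6-difluoro-4-methoxyphenyl)trimethylsilane, via 4-lithio-3,5-difluoroanisole 2 (not isolated)
Conditions: n-BuLi, THF, −78 °C; then Me3SiCl, −78 °C to rt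
Reagents that add atoms: chlorotrimethylsilane, C[Si](C)(C)Cl
Why: The hydrogen between the two fluorines (future C8) is by far the most acidic, so directed ortho-metalation and a silyl quench should block exactly this site against the later metalations.

Step 2
Reactants: 3 (2,6-difluoro-4-methoxyphenyl)trimethylsilane
Product: 5 (3-bromo-2,6-difluoro-4-methoxyphenyl)trimethylsilane, via [2,4-difluoro-6-methoxy-3-(trimethylsilyl)phenyl]lithium 4 (not isolated)
Conditions: s-BuLi, THF, −78 °C; then BrCl2C–CCl2Br, −78 °C to rt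
Reagents that add atoms: 1,2-dibromo-1,1,2,2-tetrachloroethane, ClC(Cl)(Br)C(Cl)(Cl)Br
Why: The two remaining ring hydrogens are equivalent and each lies between OMe and F, so a second directed ortho-metalation with an electrophilic bromine quench can give only one monobromide.

Step 3
Reactants: 6 methyl 2-(4-methoxyphenyl)-2-oxoacetate
Product: 7 methyl 2,2-dimethoxy-2-(4-methoxyphenyl)acetate
Conditions: HC(OMe)3, MeOH, cat. H2SO4, reflux
Reagents that add atoms: trimethyl orthoformate, COC(OC)OC; methanol, CO
Why: Acid-catalysed ketalisation with an orthoformate as water scavenger is standard for aryl glyoxylates, and the p-anisyl group stabilises the oxocarbenium ion while the ester carbonyl stays untouched.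

Step 4
Reactants: 7 methyl 2,2-dimethoxy-2-(4-methoxyphenyl)acetate
Product: 8 N,2,2-trimethoxy-2-(4-methoxyphenyl)-N-methylacetamide
Conditions: MeNHOMe·HCl, iPrMgCl, THF, −20 to 0 °C
Reagents that add atoms: N,O-dimethylhydroxylamine hydrochloride, CNOC.Cl
Why: Aminolysis of the ester by the magnesium amide formed in the flask (Weinreb amide synthesis) works on α-quaternary esters, and the ester is inductively activated by its two α-methoxy groups and cannot enolise.

Step 5
Reactants: 5 (3-bromo-2,6-difluoro-4-methoxyphenyl)trimethylsilane; 8 N,2,2-trimethoxy-2-(4-methoxyphenyl)-N-methylacetamide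
Product: 10 1-[3-bromo-4,6-difluoro-2-methoxy-5-(trimethylsilyl)phenyl]-2,2-dimethoxy-2-(4-methoxyphenyl)ethan-1-one, via [3-bromo-4,6-difluoro-2-methoxy-5-(trimethylsilyl)phenyl]lithium 9 (not isolated)
Conditions: LiN(iPr)2 (5 added to the base), THF, −78 °C; then 8, −78 to −50 °C; AcOH quench at −50 °C
Reagents that add atoms: none
Why: The amide base removes the only ring hydrogen (between OMe and F) without bromine–lithium exchange, a halogen dance would only regenerate the same aryllithium by symmetry, and the Weinreb ketone synthesis stops at the ketone because the chelated tetrahedral adduct survives until the quench.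

Step 6
Reactants: 10 1-[3-bromo-4,6-difluoro-2-methoxy-5-(trimethylsilyl)phenyl]-2,2-dimethoxy-2-(4-methoxyphenyl)ethan-1-one
Product: 11 1-(3-bromo-4,6-difluoro-2-methoxyphenyl)-2,2-dimethoxy-2-(4-methoxyphenyl)ethan-1-one
Conditions: Bu4NF·3H2O (cat.), wet THF, 0 °C to rt
Reagents that add atoms: none
Why: In this fluoride-induced protodesilylation the C–Si bond flanked by two fluorines releases a well-stabilised aryl anion equivalent that water protonates, fluoride is regenerated from Me3SiF and hydroxide, and C–Br, ketone and ketal are not affected.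

Step 7
Reactants: 11 1-(3-bromo-4,6-difluoro-2-methoxyphenyl)-2,2-dimethoxy-2-(4-methoxyphenyl)ethan-1-one; 12 2-methylbut-3-yn-2-ol
Product: 13 1-[4,6-difluoro-3-(3-hydroxy-3-methylbut-1-yn-1-yl)-2-methoxyphenyl]-2,2-dimethoxy-2-(4-methoxyphenyl)ethan-1-one
Conditions: PdCl2(PPh3)2 (cat.), CuI (cat.), Et3N, degassed DMF, 70 °C
Reagents that add atoms: none
Why: Sonogashira coupling of an electron-poor aryl bromide with this alkynol is routine, and a tertiary amine is chosen as base so that no N–H nucleophile can attack the activated C–F bonds.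

Step 8
Reactants: 13 1-[4,6-difluoro-3-(3-hydroxy-3-methylbut-1-yn-1-yl)-2-methoxyphenyl]-2,2-dimethoxy-2-(4-methoxyphenyl)ethan-1-one
Product: 14 (Z)-1-[4,6-difluoro-3-(3-hydroxy-3-methylbut-1-en-1-yl)-2-methoxyphenyl]-2,2-dimethoxy-2-(4-methoxyphenyl)ethan-1-one
Conditions: H2 (1 atm), Pd/CaCO3 poisoned with Pb(OAc)2 (Lindlar catalyst), quinoline, EtOAc, rt
Reagents that add atoms: none
Why: Lindlar semi-hydrogenation delivers both hydrogens to the same face of the alkyne on the poisoned surface and so should give the Z alkene, while aryl ketone, ketal and C–F bonds are inert.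

Step 9
Reactants: 14 (Z)-1-[4,6-difluoro-3-(3-hydroxy-3-methylbut-1-en-1-yl)-2-methoxyphenyl]-2,2-dimethoxy-2-(4-methoxyphenyl)ethan-1-one
Product: 16 1-(7-fluoro-5-methoxy-2,2-dimethyl-2H-chromen-6-yl)-2,2-dimethoxy-2-(4-methoxyphenyl)ethan-1-one, via sodium alkoxide 15 (not isolated)
Conditions: NaH, DMF (0.02 M), 0 °C to rt
Reagents that add atoms: none
Why: NaH forms the tertiary alkoxide 15, which adds to C8a from above the ring plane to give a Meisenheimer complex whose charge runs through C8 and C6 into the para ketone (helped inductively by the meta fluorine on C7), and loss of fluoride restores ring B. This is an intramolecular SNAr etherification of a carbonyl-activated fluoroarene, a known way to benzo-fused cyclic ethers. Ring C closes in a six-membered mode (O1, C2, C3, C4, C4a, C8a), formally 6-exo-trig at the C8a=C8 π bond. No stereocentre is created, and the Z geometry from step 8 becomes the endocyclic C3=C4 bond. The step needs site selectivity between two activated fluorides: the cis alkene holds the alkoxide next to C8a, whereas C7 lies para to the anchor C4a and cannot be reached, and high dilution suppresses attack on the C7 fluoride of a second molecule. The ketone cannot enolise because its α-carbon is the quaternary ketal, so the base is not consumed elsewhere.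

Step 10
Reactants: 16 1-(7-fluoro-5-methoxy-2,2-dimethyl-2H-chromen-6-yl)-2,2-dimethoxy-2-(4-methoxyphenyl)ethan-1-one
Product: 18 1-(7-hydroxy-5-methoxy-2,2-dimethyl-2H-chromen-6-yl)-2,2-dimethoxy-2-(4-methoxyphenyl)ethan-1-one, via 2-(methylsulfonyl)ethyl aryl ether 17 (not isolated)
Conditions: MeSO2CH2CH2OH, NaH, DMF, 0 °C to rt; AcOH quench
Reagents that add atoms: 2-(methylsulfonyl)ethanol, CS(=O)(=O)CCO
Why: SNAr of the sulfonylethoxide at the fluoride ortho to the ketone, followed by E1cB loss of methyl vinyl sulfone from ether 17 in the same flask, is a known hydroxide-free conversion of activated aryl fluorides into phenols and spares the non-enolisable ketone from hydroxide attack.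

Step 11
Reactants: 18 1-(7-hydroxy-5-methoxy-2,2-dimethyl-2H-chromen-6-yl)-2,2-dimethoxy-2-(4-methoxyphenyl)ethan-1-one
Product: 19 1-(7-hydroxy-5-methoxy-2,2-dimethyl-2H-chromen-6-yl)-2-(4-methoxyphenyl)ethane-1,2-dione (CNP0170833.0)
Conditions: 1 M HCl, THF, rt
Reagents that add atoms: water, O
Why: Acid-catalysed ketal hydrolysis runs through a p-anisyl-stabilised oxocarbenium ion under acid dilute enough to leave the chromene double bond and the aryl methyl ethers intact, and the dione gains a hydrogen bond from the C7 hydroxyl to the C6 carbonyl.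

**Compound list**
1 | 3,5-difluoroanisole | COc1cc(F)cc(F)c1 | starting material
2 | 4-lithio-3,5-difluoroanisole | [Li]c1c(F)cc(OC)cc1F | intermediate
3 | (2,6-difluoro-4-methoxyphenyl)trimethylsilane | COc1cc(F)c([Si](C)(C)C)c(F)c1 | intermediate
4 | [2,4-difluoro-6-methoxy-3-(trimethylsilyl)phenyl]lithium | [Li]c1c(OC)cc(F)c([Si](C)(C)C)c1F | intermediate
5 | (3-bromo-2,6-difluoro-4-methoxyphenyl)trimethylsilane | COc1cc(F)c([Si](C)(C)C)c(F)c1Br | intermediate
6 | methyl 2-(4-methoxyphenyl)-2-oxoacetate | COC(=O)C(=O)c1ccc(OC)cc1 | starting material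
7 | methyl 2,2-dimethoxy-2-(4-methoxyphenyl)acetate | COC(=O)C(OC)(OC)c1ccc(OC)cc1 | intermediate
8 | N,2,2-trimethoxy-2-(4-methoxyphenyl)-N-methylacetamide | CON(C)C(=O)C(OC)(OC)c1ccc(OC)cc1 | intermediate
9 | [3-bromo-4,6-difluoro-2-methoxy-5-(trimethylsilyl)phenyl]lithium | [Li]c1c(OC)c(Br)c(F)c([Si](C)(C)C)c1F | intermediate
10 | 1-[3-bromo-4,6-difluoro-2-methoxy-5-(trimethylsilyl)phenyl]-2,2-dimethoxy-2-(4-methoxyphenyl)ethan-1-one | COc1ccc(C(OC)(OC)C(=O)c2c(F)c([Si](C)(C)C)c(F)c(Br)c2OC)cc1 | intermediate
11 | 1-(3-bromo-4,6-difluoro-2-methoxyphenyl)-2,2-dimethoxy-2-(4-methoxyphenyl)ethan-1-one | COc1ccc(C(OC)(OC)C(=O)c2c(F)cc(F)c(Br)c2OC)cc1 | intermediate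
12 | 2-methylbut-3-yn-2-ol | CC(C)(O)C#C | starting material
13 | 1-[4,6-difluoro-3-(3-hydroxy-3-methylbut-1-yn-1-yl)-2-methoxyphenyl]-2,2-dimethoxy-2-(4-methoxyphenyl)ethan-1-one | COc1ccc(C(OC)(OC)C(=O)c2c(F)cc(F)c(C#CC(C)(C)O)c2OC)cc1 | intermediate
14 | (Z)-1-[4,6-difluoro-3-(3-hydroxy-3-methylbut-1-en-1-yl)-2-methoxyphenyl]-2,2-dimethoxy-2-(4-methoxyphenyl)ethan-1-one | COc1ccc(C(OC)(OC)C(=O)c2c(F)cc(F)c(/C=C\C(C)(C)O)c2OC)cc1 | intermediate
15 | sodium alkoxide of 14 | COc1ccc(C(OC)(OC)C(=O)c2c(F)cc(F)c(/C=C\C(C)(C)[O-])c2OC)cc1.[Na+] | intermediate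
16 | 1-(7-fluoro-5-methoxy-2,2-dimethyl-2H-chromen-6-yl)-2,2-dimethoxy-2-(4-methoxyphenyl)ethan-1-one | COc1ccc(C(OC)(OC)C(=O)c2c(F)cc3c(c2OC)C=CC(C)(C)O3)cc1 | intermediate
17 | 2,2-dimethoxy-1-{5-methoxy-2,2-dimethyl-7-[2-(methylsulfonyl)ethoxy]-2H-chromen-6-yl}-2-(4-methoxyphenyl)ethan-1-one | COc1ccc(C(OC)(OC)C(=O)c2c(OCCS(C)(=O)=O)cc3c(c2OC)C=CC(C)(C)O3)cc1 | intermediate
18 | 1-(7-hydroxy-5-methoxy-2,2-dimethyl-2H-chromen-6-yl)-2,2-dimethoxy-2-(4-methoxyphenyl)ethan-1-one | COc1ccc(C(OC)(OC)C(=O)c2c(O)cc3c(c2OC)C=CC(C)(C)O3)cc1 | intermediate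
19 | 1-(7-hydroxy-5-methoxy-2,2-dimethyl-2H-chromen-6-yl)-2-(4-methoxyphenyl)ethane-1,2-dione | COc1ccc(C(=O)C(=O)c2c(O)cc3c(c2OC)C=CC(C)(C)O3)cc1 | target

**Step count**
Total steps: 11. The longest linear sequence is 9 steps, from 1 to 19 through steps 1, 2 and 5 to 11. Steps 3 and 4 form the two-step side branch.

**Steps most likely to fail**

Step 10.
- What may go wrong: once ring C is closed, O1 donates into the ketone, and the carbonyl is squeezed between two ortho substituents. Displacement of the C7 fluoride may therefore be sluggish. Alkoxide addition to the non-enolisable ketone, followed by C–C cleavage, may then compete.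
- Fallback, from 11 back to 18: the C7 oxygen would be introduced before ring C exists, while ring B still carries two fluorines and the bromine.
- Compound 11 would be treated with sodium 4-methoxybenzyl oxide in toluene. In this non-polar medium the cation bridges the ketone oxygen and the alkoxide and steers attack to the ortho fluoride. The product should be 1-{3-bromo-4-fluoro-2-methoxy-6-[(4-methoxybenzyl)oxy]phenyl}-2,2-dimethoxy-2-(4-methoxyphenyl)ethan-1-one F1.
- Sonogashira coupling of F1 with 12 would give 1-{4-fluoro-3-(3-hydroxy-3-methylbut-1-yn-1-yl)-2-methoxy-6-[(4-methoxybenzyl)oxy]phenyl}-2,2-dimethoxy-2-(4-methoxyphenyl)ethan-1-one F2.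
- Lindlar reduction of F2 would give (Z)-1-{4-fluoro-3-(3-hydroxy-3-methylbut-1-en-1-yl)-2-methoxy-6-[(4-methoxybenzyl)oxy]phenyl}-2,2-dimethoxy-2-(4-methoxyphenyl)ethan-1-one F3.
- NaH in DMF would close ring C by the same para displacement, now the entropically favoured one of the two substitutions. This gives 2,2-dimethoxy-1-{5-methoxy-7-[(4-methoxybenzyl)oxy]-2,2-dimethyl-2H-chromen-6-yl}-2-(4-methoxyphenyl)ethan-1-one F4.
- DDQ in wet CH2Cl2 would then cleave the benzyl ether and reach 18.

Step 5.
- What may go wrong: capture of a hindered aryllithium by an α-quaternary Weinreb amide may be too slow at the temperatures where the ortho-fluoro aryllithium is stable. Loss of LiF to an aryne, or base-induced breakdown of the N-methoxy amide, may then take over.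
- Fallback, from 8 and 5 back to 10: amide 8 would be reduced with iBu2AlH (THF, −78 °C) to 2,2-dimethoxy-2-(4-methoxyphenyl)acetaldehyde F5.
- F5 is a much smaller and more reactive electrophile and should trap aryllithium 9 at −78 °C. The product would be racemic 1-[3-bromo-4,6-difluoro-2-methoxy-5-(trimethylsilyl)phenyl]-2,2-dimethoxy-2-(4-methoxyphenyl)ethan-1-ol F6.
- Oxidation of F6 with Dess–Martin periodinane erases the carbinol centre and returns to 10.

Step 9.
- What may go wrong: the C6 carbonyl lies between OMe and F and bears a quaternary α-carbon, so it may be twisted out of conjugation. Addition of the hindered tertiary alkoxide would then slow down. Intermolecular attack on the C7 fluoride, leading to oligomerisation, may become competitive.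
- Fallback, from 14 back to 18: the polarity of the closure would be reversed.
- Compound 14 would be warmed in DMF with an excess of sodium 2-(trimethylsilyl)ethoxide, a small primary alkoxide that outruns the internal one. Both fluorides would be replaced to give (Z)-1-{3-(3-hydroxy-3-methylbut-1-en-1-yl)-2-methoxy-4,6-bis[2-(trimethylsilyl)ethoxy]phenyl}-2,2-dimethoxy-2-(4-methoxyphenyl)ethan-1-one F7.
- Bu4NF would fragment both silylethyl ethers to (Z)-1-[4,6-dihydroxy-3-(3-hydroxy-3-methylbut-1-en-1-yl)-2-methoxyphenyl]-2,2-dimethoxy-2-(4-methoxyphenyl)ethan-1-one F8.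
- Pyridinium tosylate in CH2Cl2 would then ionise the tertiary allylic alcohol. Only the C8a hydroxyl can reach the cation, so ring C closes through O1–C2, the classical cyclodehydration of cis o-hydroxystyryl carbinols, to give 18.

**Further compounds**
F1 | step 10 | 1-{3-bromo-4-fluoro-2-methoxy-6-[(4-methoxybenzyl)oxy]phenyl}-2,2-dimethoxy-2-(4-methoxyphenyl)ethan-1-one | COc1ccc(COc2cc(F)c(Br)c(OC)c2C(=O)C(OC)(OC)c2ccc(OC)cc2)cc1
F2 | step 10 | 1-{4-fluoro-3-(3-hydroxy-3-methylbut-1-yn-1-yl)-2-methoxy-6-[(4-methoxybenzyl)oxy]phenyl}-2,2-dimethoxy-2-(4-methoxyphenyl)ethan-1-one | COc1ccc(COc2cc(F)c(C#CC(C)(C)O)c(OC)c2C(=O)C(OC)(OC)c2ccc(OC)cc2)cc1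
F3 | step 10 | (Z)-1-{4-fluoro-3-(3-hydroxy-3-methylbut-1-en-1-yl)-2-methoxy-6-[(4-methoxybenzyl)oxy]phenyl}-2,2-dimethoxy-2-(4-methoxyphenyl)ethan-1-one | COc1ccc(COc2cc(F)c(/C=C\C(C)(C)O)c(OC)c2C(=O)C(OC)(OC)c2ccc(OC)cc2)cc1
F4 | step 10 | 2,2-dimethoxy-1-{5-methoxy-7-[(4-methoxybenzyl)oxy]-2,2-dimethyl-2H-chromen-6-yl}-2-(4-methoxyphenyl)ethan-1-one | COc1ccc(COc2cc3c(c(OC)c2C(=O)C(OC)(OC)c2ccc(OC)cc2)C=CC(C)(C)O3)cc1
F5 | step 5 | 2,2-dimethoxy-2-(4-methoxyphenyl)acetaldehyde | COc1ccc(C(OC)(OC)C=O)cc1
F6 | step 5 | 1-[3-bromo-4,6-difluoro-2-methoxy-5-(trimethylsilyl)phenyl]-2,2-dimethoxy-2-(4-methoxyphenyl)ethan-1-ol (racemic) | COc1ccc(C(OC)(OC)C(O)c2c(F)c([Si](C)(C)C)c(F)c(Br)c2OC)cc1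
F7 | step 9 | (Z)-1-{3-(3-hydroxy-3-methylbut-1-en-1-yl)-2-methoxy-4,6-bis[2-(trimethylsilyl)ethoxy]phenyl}-2,2-dimethoxy-2-(4-methoxyphenyl)ethan-1-one | COc1ccc(C(OC)(OC)C(=O)c2c(OCC[Si](C)(C)C)cc(OCC[Si](C)(C)C)c(/C=C\C(C)(C)O)c2OC)cc1
F8 | step 9 | (Z)-1-[4,6-dihydroxy-3-(3-hydroxy-3-methylbut-1-en-1-yl)-2-methoxyphenyl]-2,2-dimethoxy-2-(4-methoxyphenyl)ethan-1-one | COc1ccc(C(OC)(OC)C(=O)c2c(O)cc(O)c(/C=C\C(C)(C)O)c2OC)cc1
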